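(The data stem from a simulated flask for substances that don't exist.)

| flask | L | J | G | E | remark | time |
|---|---|---|---|---|---|---|
| zeta | 0.020 M | 3 equiv | 15 mol% | 10 mol% | run made earlier |  |
| delta | 0.020 M | 3 equiv | 15 mol% | 22 mol% | run made earlier |  |
| beta | 0.020 M | 3 equiv | 7.5 mol% | 15 mol% | run made earlier |  |
| flask | 0.020 M | 3.00 equiv | 15 mol% | 15 mol% |  | 20 min |

| run | time / min | D / % | Q / % |
|---|---|---|---|
| zeta | 3.00 | 32.7 | 66.7 |
| zeta | 6.00 | 32.8 | 67.2 |
| zeta | 10.0 | 33.2 | 66.8 |
| zeta | 12.0 | 33.0 | 66.7 |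
| zeta | 15.0 | 32.5 | 67.2 |
| zeta | 20.0 | 32.8 | 66.8 |
| delta | 1.33 | 31.1 | 63.3 |
| delta | 4.00 | 32.5 | 67.3 |
| delta | 8.00 | 33.0 | 66.9 |
| delta | 10.0 | 32.9 | 67.1 |
| delta | 15.0 | 32.9 | 66.9 |
| delta | 20.0 | 33.0 | 67.2 |
| beta | 2.00 | 30.7 | 61.5 |
| beta | 5.00 | 32.9 | 66.9 |
| beta | 10.0 | 32.6 | 66.9 |
| beta | 15.0 | 32.8 | 67.1 |
| beta | 20.0 | 32.7 | 67.3 |

(scatter of a reading: 0.3 percentage points)



1. share of D in D plus Q at 8.0 s
2. share of D in D plus Q at 1.5 min
3. share of D in D plus Q at 20 min

- In the delta run the amounts of D and Q reach 33.0% and 67.2% of the L charged at 20.0 min, so the plateau share s, meaning D over D plus Q (thermodynamic control, if the pair equilibrates), reads 32.9%, and just a correction to it needs reckoning.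
- Two times make that correction: τ, the unknown relaxation time of D and Q, and a, the age of the product, meaning product present over its rate of arrival.
- Supposing fresh product arrives as D, the share stands above s by about (1 − s)τ/a.
- At 1.33 min the delta run, with the G loading of the flask, has 5.60% of its L unaccounted for, which gives a first-order supply time t_s of 27.7 s and an age of 7.78 min, and its share there shows no excess beyond the scatter.
- Carrying that supply time over to the flask, whose E loading of 15 mol% is lower than the 22 mol% of the delta run, gives an age at 1.5 min of 11.4 min, so my reckoning, which sets that difference aside, puts the flask's share at s then and at 20 min.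
- At 8.0 s the same reckoning gives the flask an age of 9.28 s, so a correction too small to see in the delta reading is larger there by a factor 50.3, and the flask's share may stand above s.
- The forecast gives 35% (22% to 60%), 33% and 32.9%, holding of the earliest readings that “any relaxation is already complete by that point”.
- The flask gives 41.0%, 33.0% and 32.9%, so the share at 8.0 s stands 8 percentage points above s.

    L + G → G + Z (k = 18.9 L mol⁻¹ s⁻¹)
    E + Z ⇌ X (K = 74.3 L mol⁻¹, k = 62.0 L mol⁻¹ s⁻¹)
    J + X → E + D (k = 7.94 L mol⁻¹ s⁻¹)
    D ⇌ Q (K = 2.04, k = 1.19 s⁻¹)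

- In the flask, D and Q relax with a half-life of 0.391 s, far shorter than the 0.20 min half-life of L by its step at 0.535 min. D arrives first and Q comes from it, and the two stand level at 0.0669 min.
- In the neighbour flask with 1.80 equiv of J, s puts 32.9% of the L charged as D at the end, provided its L is turned over completely; the computed amount is 32.9%, with 0% of its L and 44% of its J left and a share of 41.1% at 8.0 s.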